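Start from what stays over: Monday's charges 0.0600 M of coupling partner against 0.050 M of starting material, the limiting reagent, so coupling partner must remain and the starting material is what needs accounting for.

| flask | starting material | coupling partner | remark | time |
|---|---|---|---|---|
| birch | 0.013 M (fed, over 12 h) | 0.060 M | run made earlier; the fed solution adds 1.0 times the starting volume |  |
| maple | 0.033 M (fed, over 12 h) | 0.060 M | run made earlier; the fed solution adds 1.0 times the starting volume |  |
| Tuesday's | 0.025 M | 0.0600 M | everything together at the start, the whole solution of starting material included, so that from the start the volume is larger by 1.0 times the starting volume | 3.0 d |
| Monday's | 0.050 M (fed, over 12 h) | 0.0600 M | the fed solution adds 1.0 times the starting volume | 3.0 d |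

| run | time / h | target / % |
|---|---|---|
| birch | 3.00 | 5 |
| birch | 5.00 | 10 |
| birch | 10.0 | 30 |
| birch | 20.0 | 60 |
| birch | 40.0 | 85 |
| maple | 3.00 | 2 |
| maple | 10.0 | 23 |
| maple | 15.0 | 48 |
| maple | 25.0 | 64 |
| maple | 40.0 | 76 |

(readings scatter by 1.5 percentage points)

- amounts are per litre of the starting volume; all of the dose is in the solution fed
- percentages count the whole charge, also what has not yet gone in

* the flask that ends with the higher amount of target, in percent of the starting material charged, or "neither" when 2 percentage points or less lies between them (Tuesday's / Monday's / neither)
* final target, as a percentage of the starting material charged, in Tuesday's
* final target, as a percentage of the starting material charged, in Monday's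

Write the balance of starting material: the charge ends as target, as loss, or unconverted. Now read the loss. At 40.0 h maple stood at 76%, below birch at 85%, and maple carried the heavier charge. So suppose that starting material is lost by meeting itself while it couples by meeting coupling partner; the lost share then follows [starting material]/[coupling partner]. Count both charges per litre of starting volume, and the dilution cancels: Tuesday's has 2.40 equivalents, Monday's 1.20.

But maple was still rising, by 12 percentage points over its last interval. Allow half of that rise again, and my estimate of its final target is 82.0%. Multiplying its lost share by its equivalents gives 0.327, the loss product, lost share times equivalents.

Test it on birch, which it has not seen: it gives an estimated final target of 92.9%, and birch, still climbing, has not contradicted that. So I reckon 86.4% for Tuesday's and 72.8% for Monday's.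

Object: those runs were fed, and Tuesday's is not. Yet at 10.0 h maple had 83.3% of its charge in and 23% as target, so 60 points stood unconverted or lost, and the feed kept little out of the solution. Object again: these are rough estimates of the final target, not bounds, and both flasks are read at 3.0 d. Watch Monday's tail, since its excess is 0.0100 M per starting litre against 0.0350 M in Tuesday's; any shortfall there widens the gap. Expect Tuesday's ahead.

The forecast gave neither, with 73% for Tuesday's and 75% for Monday's, holding that “the excess is thin and the finish is slow”.

The flasks give Tuesday's: 84.5% in Tuesday's and 74.1% in Monday's.

    starting material + coupling partner → target + released group (k = 6.93 × 10⁻⁴ /M/s)
    2 starting material → self-condensation product (k = 2.46 × 10⁻⁴ /M/s)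

Multiply what did not become target by the equivalents: Tuesday's gives 0.372 and Monday's 0.311, against the reckoned 0.327. Now take the neighbouring flask, Tuesday's with 0.10 M of coupling partner, which has 4.00 equivalents. The same product predicts a lost share of 8.18%, so 91.8% of target. That flask ended with 91.4% of target and 8.57% of self-condensation product, with 77% of its coupling partner still over.

The earlier runs and the new flask are simulated on assumed constants; the scatter is artificial.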